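The C8–C9 bond of the seven-membered ring B (C1-C2-C3-C7-C8-C9-C10) is the disconnection on which the plan rests. The key step exploits the fact that C9 is the β-carbon of the C1 enone while C8 is a neopentyl methylene on quaternary C7. A nucleophilic C8 radical adds 7-endo to C9 and expels a phenylsulfonyl group from that same carbon, so ring B and its C9=C10 alkene form in one operation without touching C3, C4 or C7. The precursor is the complete ring A cyclopentane (C3 silyl ether, C4 isopropyl, C7 methyl, all cis) bearing an iodomethyl group on C7 and an (E)-β-phenylsulfonyl enone arm on C3, with the iodide installed before any electrophilic alkene exists.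

Key step: step 12

Assumption: atom labels are C1 (CH–O-acyl), C2, C3 (C–OH), C4 (CH–iPr), C5, C6, C7 (C–CH3), C8, C9=C10 (C10–CH3), and ring A is C3-C4-C5-C6-C7. The SMILES encodes a cis ring fusion with C3–OH, C7–CH3 and C4–iPr on one face and the C1 ester on the other, and that isomer is made. The antipode of the phase-transfer catalyst in step 1 that leads to the (S) ester is fixed in a trial run, both antipodes being available.

Step 1
Reactants: 1 tert-butyl 2-oxocyclopentane-1-carboxylate
Product: 2 tert-butyl (1S)-1-methyl-2-oxocyclopentane-1-carboxylate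
Conditions: MeI (excess), C2-symmetric N-spiro bis(binaphthyl)ammonium bromide with 3,4,5-trifluorophenyl groups at the 3,3′ positions (1–2 mol %), CsOH·H2O, toluene, −40 °C
Reagents that add atoms: iodomethane, CI
Why: Asymmetric phase-transfer C-methylation of a cyclic β-keto ester: the enolate travels as a tight ion pair with the chiral ammonium cation, which shields one enolate face and so sets the quaternary C7 centre, while the bulky tert-butyl ester disfavours O-alkylation and ester hydrolysis.

Step 2
Reactants: 2 tert-butyl (1S)-1-methyl-2-oxocyclopentane-1-carboxylate; 3 acetone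
Product: 4 tert-butyl (1S)-3-(2-hydroxypropan-2-yl)-1-methyl-2-oxocyclopentane-1-carboxylate (both C3 epimers)
Conditions: LiN(iPr)2, THF, −78 °C; ZnCl2; 3, −78 to −40 °C; AcOH quench
Reagents that add atoms: none
Why: Directed aldol addition: C4 is the only enolisable position of 2, and the zinc enolate adds to acetone as a chelated aldolate that resists retro-aldol reversal; the transient C4 centre needs no control because it becomes sp2 in step 3.

Step 3
Reactants: 4 tert-butyl (1S)-3-(2-hydroxypropan-2-yl)-1-methyl-2-oxocyclopentane-1-carboxylate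
Product: 6 tert-butyl (1S)-1-methyl-2-oxo-3-(propan-2-ylidene)cyclopentane-1-carboxylate, via tertiary mesylate 5 (not isolated)
Conditions: MsCl, Et3N, DMAP (cat.), CH2Cl2, 0 °C; then DBU, rt
Reagents that add atoms: none
Why: Aldol dehydration by mesylation of the tertiary alcohol (sulfene pathway) followed by E1cB loss of mesylate through the C4 enolate, with DBU drawing any isopropenyl isomer into conjugation, should give the tetrasubstituted exocyclic enone that has no α-hydrogen left.

Step 4
Reactants: 6 tert-butyl (1S)-1-methyl-2-oxo-3-(propan-2-ylidene)cyclopentane-1-carboxylate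
Product: 7 (2R)-2-(hydroxymethyl)-2-methyl-5-(propan-2-ylidene)cyclopentan-1-ol (both C1 epimers)
Conditions: LiAlH4 (excess), THF, 0 °C to rt
Reagents that add atoms: none
Why: Exhaustive hydride reduction (1,2-reduction of the hindered enone carbonyl and reduction of the ester to the primary alcohol); the C3 carbinol configuration is left uncontrolled because step 5 removes it.

Step 5
Reactants: 7 (2R)-2-(hydroxymethyl)-2-methyl-5-(propan-2-ylidene)cyclopentan-1-ol
Product: 8 (2R)-2-(hydroxymethyl)-2-methyl-5-(propan-2-ylidene)cyclopentan-1-one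
Conditions: activated MnO2 (excess), CH2Cl2, rt
Reagents that add atoms: none
Why: Chemoselective allylic oxidation: MnO2 oxidises the allylic secondary alcohol back to the enone and leaves the saturated neopentyl primary alcohol alone, so the ester has been exchanged for a free hydroxymethyl group without a protecting group.

Step 6
Reactants: 8 (2R)-2-(hydroxymethyl)-2-methyl-5-(propan-2-ylidene)cyclopentan-1-one
Product: 9 (2R,5R)-2-(hydroxymethyl)-2-methyl-5-(propan-2-yl)cyclopentan-1-one (isopropyl trans to CH2OH, cis to the ring methyl)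
Conditions: H2 (1–4 atm), [Ir(cod)(PCy3)(py)]PF6 (5–10 mol %, in portions), CH2Cl2, 0 °C to rt
Reagents that add atoms: none
Why: Hydroxyl-directed homogeneous hydrogenation: the C8 hydroxyl binds the cationic iridium centre and guides H2 onto the alkene face that carries the hydroxymethyl group, so that hydrogen enters C4 cis to C8 and the new C4 centre has isopropyl trans to CH2OH and cis to the C7 methyl, a relationship that the enolisable ketone could not reach reliably by equilibration.

Step 7
Reactants: 9 (2R,5R)-2-(hydroxymethyl)-2-methyl-5-(propan-2-yl)cyclopentan-1-one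
Product: 11 (2S,5R)-2-(iodomethyl)-2-methyl-5-(propan-2-yl)cyclopentan-1-one, via neopentyl triflate 10 (not isolated)
Conditions: Tf2O, 2,6-lutidine, CH2Cl2, −78 °C; then n-Bu4NI, −78 °C to rt
Reagents that add atoms: tetrabutylammonium iodide, CCCC[N+](CCCC)(CCCC)CCCC.[I-]
Why: Alcohol activation and SN2 displacement: a neopentyl triflate is displaced by iodide near room temperature in a non-ionising solvent, which avoids the heating that neopentyl halogenations otherwise need and so protects the enolisable C4 centre, and with no hydrogen on C7 elimination cannot compete; the iodide is placed now because later carbonyl arms would either participate in or be attacked under halogenation conditions.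

Step 8
Reactants: 11 (2S,5R)-2-(iodomethyl)-2-methyl-5-(propan-2-yl)cyclopentan-1-one; 12 N-methoxy-N-methylacetamide
Product: 13 2-[(1S,2S,5R)-1-hydroxy-2-(iodomethyl)-2-methyl-5-(propan-2-yl)cyclopentyl]-N-methoxy-N-methylacetamide
Conditions: 12, LiN(iPr)2, THF, −78 °C; anhydrous CeCl3, −78 °C; then 11, −78 °C; AcOH quench at −78 °C
Reagents that add atoms: none
Why: Aldol addition of an amide enolate to a ketone, carried out with the weakly basic cerium enolate to suppress enolisation of the hindered ketone: the nucleophile approaches C3 from the face opposite the cis-disposed C4 isopropyl and C7 methyl groups (the face of CH2I), which sets C3 with its oxygen cis to both.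

Step 9
Reactants: 13 2-[(1S,2S,5R)-1-hydroxy-2-(iodomethyl)-2-methyl-5-(propan-2-yl)cyclopentyl]-N-methoxy-N-methylacetamide
Product: 14 2-[(1S,2S,5R)-2-(iodomethyl)-2-methyl-5-(propan-2-yl)-1-[(trimethylsilyl)oxy]cyclopentyl]-N-methoxy-N-methylacetamide
Conditions: TMSOTf, 2,6-lutidine, CH2Cl2, −78 to 0 °C
Reagents that add atoms: trimethylsilyl trifluoromethanesulfonate, C[Si](C)(C)OS(=O)(=O)C(F)(F)F
Why: Silylation of a tertiary alcohol with a silyl triflate: the small trimethylsilyl group is chosen because the hydroxyl lies between the cis methyl and isopropyl groups, which then shield the ether, and capping the oxygen blocks retro-aldol cleavage and alkoxide-triggered fragmentation toward the C8–I bond in the basic steps that follow.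

Step 10
Reactants: 14 2-[(1S,2S,5R)-2-(iodomethyl)-2-methyl-5-(propan-2-yl)-1-[(trimethylsilyl)oxy]cyclopentyl]-N-methoxy-N-methylacetamide; 15 isopropenylmagnesium bromide (prop-1-en-2-ylmagnesium bromide, commercial THF solution)
Product: 16 1-[(1S,2S,5R)-2-(iodomethyl)-2-methyl-5-(propan-2-yl)-1-[(trimethylsilyl)oxy]cyclopentyl]-3-methylbut-3-en-2-one
Conditions: 15 (2–3 equiv), THF, −20 to 0 °C; aq. NH4Cl
Reagents that add atoms: none
Why: Weinreb ketone synthesis: the stable magnesium chelate of the tetrahedral adduct prevents over-addition, and the neopentyl iodide is inert to the Grignard reagent at this temperature.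

Step 11
Reactants: 16 1-[(1S,2S,5R)-2-(iodomethyl)-2-methyl-5-(propan-2-yl)-1-[(trimethylsilyl)oxy]cyclopentyl]-3-methylbut-3-en-2-one; 17 sodium benzenesulfinate
Product: 19 (3E)-1-[(1S,2S,5R)-2-(iodomethyl)-2-methyl-5-(propan-2-yl)-1-[(trimethylsilyl)oxy]cyclopentyl]-3-methyl-4-(phenylsulfonyl)but-3-en-2-one, via α-iodo β-sulfonyl ketone 18 (not isolated)
Conditions: PhSO2Na (17), I2, CH2Cl2/H2O, rt, visible light; then Et3N (1.1 equiv), CH2Cl2, 0 °C
Reagents that add atoms: none
Why: Iodosulfonylation–dehydroiodination: benzenesulfonyl iodide formed in the flask transfers a sulfonyl radical to the terminal CH2 (C9) and iodine to the tertiary α-keto radical at C10, and one equivalent of triethylamine then removes HI through the acidic CH2SO2 hydrogen to give the vinyl sulfone with sulfonyl trans to acyl, the less strained geometry, while the short cold base treatment avoids drift to the allyl sulfone.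

Step 12
Reactants: 19 (3E)-1-[(1S,2S,5R)-2-(iodomethyl)-2-methyl-5-(propan-2-yl)-1-[(trimethylsilyl)oxy]cyclopentyl]-3-methyl-4-(phenylsulfonyl)but-3-en-2-one
Product: 20 (3R,3aS,8aR)-6,8a-dimethyl-3-(propan-2-yl)-3a-[(trimethylsilyl)oxy]-2,3,3a,4,8,8a-hexahydroazulen-5(1H)-one
Conditions: (Me3Si)3SiH (1.3 equiv) and AIBN (0.3 equiv) added by syringe pump over 8 h, benzene (0.005 M), 80 °C
Reagents that add atoms: none
Why: Proposed new method: iodine transfer from C8 to the tris(trimethylsilyl)silyl radical leaves a primary radical that bonds to C9, the sulfonyl-bearing carbon β to the C1 carbonyl; the tertiary α-keto radical at C10 then ejects PhSO2• from C9 by β-scission, which puts the C9=C10 double bond back inside the new ring, and chain transfer occurs when PhSO2• abstracts hydrogen from the silane to regenerate the silyl radical. The nearest precedent combines two known reaction types, intermolecular radical vinylation by addition–fragmentation of β-sulfonyl or β-stannyl acrylates and 7-endo ring closures of alkyl radicals onto enones whose carbonyl is part of the new ring. Ring B closes in the 7-endo-trig mode. The step creates no stereocentre, and the three existing ones on ring A lie away from the reacting carbons. It needs bonding at C9 in preference to 6-exo bonding at C10 and to hydrogen transfer to the uncyclised radical; the polarity match between the nucleophilic radical and the enone β-carbon, the methyl group on C10, the (E) geometry that lets the enone sit s-trans with C9 turned toward C8, the cis placement of the C8 and C2 arms on ring A, and slow silane addition at high dilution secure this. The C8 radical has no rearrangement pathway open to it, and iodine abstraction by the silyl radical is faster than its addition to the vinyl sulfone.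

Step 13
Reactants: 20 (3R,3aS,8aR)-6,8a-dimethyl-3-(propan-2-yl)-3a-[(trimethylsilyl)oxy]-2,3,3a,4,8,8a-hexahydroazulen-5(1H)-one
Product: 21 (3R,3aS,8aR)-3a-hydroxy-6,8a-dimethyl-3-(propan-2-yl)-2,3,3a,4,8,8a-hexahydroazulen-5(1H)-one
Conditions: HF·pyridine, pyridine, THF, 0 °C
Reagents that add atoms: none
Why: Fluoride-mediated silyl ether cleavage under buffered, slightly acidic conditions, chosen because a basic fluoride source could open ring B by retro-aldol cleavage of the β-hydroxy ketone.

Step 14
Reactants: 21 (3R,3aS,8aR)-3a-hydroxy-6,8a-dimethyl-3-(propan-2-yl)-2,3,3a,4,8,8a-hexahydroazulen-5(1H)-one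
Product: 22 (3R,3aS,5R,8aR)-6,8a-dimethyl-3-(propan-2-yl)-1,2,3,3a,4,5,8,8a-octahydroazulene-3a,5-diol
Conditions: Me4NBH(OAc)3, MeCN/AcOH (1:1), −30 to −20 °C
Reagents that add atoms: none
Why: Evans–Saksena hydroxyl-directed reduction: the C3 hydroxyl exchanges onto boron and hands hydride to the C1 carbonyl from its own face, which sets C1 with its hydroxyl trans (1,3-anti) to the C3 hydroxyl, and triacetoxyborohydride reduces the enone only in the 1,2 sense.

Step 15
Reactants: 22 (3R,3aS,5R,8aR)-6,8a-dimethyl-3-(propan-2-yl)-1,2,3,3a,4,5,8,8a-octahydroazulene-3a,5-diol; 23 3,4-dimethoxybenzoyl chloride (veratroyl chloride, commercial)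
Product: 24 (3R,3aS,5R,8aR)-3a-hydroxy-6,8a-dimethyl-3-(propan-2-yl)-1,2,3,3a,4,5,8,8a-octahydroazulen-5-yl 3,4-dimethoxybenzoate (target)
Conditions: 23, pyridine, DMAP (cat.), CH2Cl2, 0 °C to rt
Reagents that add atoms: none
Why: DMAP-catalysed acylation of an alcohol with an acid chloride, selective for the secondary allylic C1 hydroxyl because the tertiary C3 hydroxyl between the methyl and isopropyl groups is too hindered to react.

Compound list
1 | tert-butyl 2-oxocyclopentane-1-carboxylate | CC(C)(C)OC(=O)C1CCCC1=O | starting material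
2 | tert-butyl (1S)-1-methyl-2-oxocyclopentane-1-carboxylate | O=C1CCC[C@]1(C)C(=O)OC(C)(C)C | intermediate
3 | acetone | CC(C)=O | starting material
4 | tert-butyl (1S)-3-(2-hydroxypropan-2-yl)-1-methyl-2-oxocyclopentane-1-carboxylate (C3 epimers) | O=C1C(C(C)(C)O)CC[C@]1(C)C(=O)OC(C)(C)C | intermediate
5 | tert-butyl (1S)-3-[2-(methanesulfonyloxy)propan-2-yl]-1-methyl-2-oxocyclopentane-1-carboxylate | O=C1C(C(C)(C)OS(C)(=O)=O)CC[C@]1(C)C(=O)OC(C)(C)C | intermediate (not isolated)
6 | tert-butyl (1S)-1-methyl-2-oxo-3-(propan-2-ylidene)cyclopentane-1-carboxylate | O=C1C(=C(C)C)CC[C@]1(C)C(=O)OC(C)(C)C | intermediate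
7 | (2R)-2-(hydroxymethyl)-2-methyl-5-(propan-2-ylidene)cyclopentan-1-ol (C1 epimers) | OC1C(=C(C)C)CC[C@]1(C)CO | intermediate
8 | (2R)-2-(hydroxymethyl)-2-methyl-5-(propan-2-ylidene)cyclopentan-1-one | O=C1C(=C(C)C)CC[C@]1(C)CO | intermediate
9 | (2R,5R)-2-(hydroxymethyl)-2-methyl-5-(propan-2-yl)cyclopentan-1-one | O=C1[C@@H](C(C)C)CC[C@]1(C)CO | intermediate
10 | [(1R,3R)-1-methyl-2-oxo-3-(propan-2-yl)cyclopentyl]methyl trifluoromethanesulfonate | O=C1[C@@H](C(C)C)CC[C@]1(C)COS(=O)(=O)C(F)(F)F | intermediate (not isolated)
11 | (2S,5R)-2-(iodomethyl)-2-methyl-5-(propan-2-yl)cyclopentan-1-one | O=C1[C@@H](C(C)C)CC[C@]1(C)CI | intermediate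
12 | N-methoxy-N-methylacetamide | CON(C)C(C)=O | starting material
13 | 2-[(1S,2S,5R)-1-hydroxy-2-(iodomethyl)-2-methyl-5-(propan-2-yl)cyclopentyl]-N-methoxy-N-methylacetamide | CON(C)C(=O)C[C@]1(O)[C@@H](C(C)C)CC[C@]1(C)CI | intermediate
14 | 2-[(1S,2S,5R)-2-(iodomethyl)-2-methyl-5-(propan-2-yl)-1-[(trimethylsilyl)oxy]cyclopentyl]-N-methoxy-N-methylacetamide | CON(C)C(=O)C[C@]1(O[Si](C)(C)C)[C@@H](C(C)C)CC[C@]1(C)CI | intermediate
15 | isopropenylmagnesium bromide | C=C(C)[Mg]Br | starting material
16 | 1-[(1S,2S,5R)-2-(iodomethyl)-2-methyl-5-(propan-2-yl)-1-[(trimethylsilyl)oxy]cyclopentyl]-3-methylbut-3-en-2-one | C=C(C)C(=O)C[C@]1(O[Si](C)(C)C)[C@@H](C(C)C)CC[C@]1(C)CI | intermediate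
17 | sodium benzenesulfinate | [Na+].[O-]S(=O)c1ccccc1 | starting material
18 | 3-iodo-1-[(1S,2S,5R)-2-(iodomethyl)-2-methyl-5-(propan-2-yl)-1-[(trimethylsilyl)oxy]cyclopentyl]-3-methyl-4-(phenylsulfonyl)butan-2-one (C3 epimers) | O=S(=O)(c1ccccc1)CC(C)(I)C(=O)C[C@]1(O[Si](C)(C)C)[C@@H](C(C)C)CC[C@]1(C)CI | intermediate (not isolated)
19 | (3E)-1-[(1S,2S,5R)-2-(iodomethyl)-2-methyl-5-(propan-2-yl)-1-[(trimethylsilyl)oxy]cyclopentyl]-3-methyl-4-(phenylsulfonyl)but-3-en-2-one | O=S(=O)(c1ccccc1)/C=C(\C)C(=O)C[C@]1(O[Si](C)(C)C)[C@@H](C(C)C)CC[C@]1(C)CI | intermediate (key-step precursor)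
20 | (3R,3aS,8aR)-6,8a-dimethyl-3-(propan-2-yl)-3a-[(trimethylsilyl)oxy]-2,3,3a,4,8,8a-hexahydroazulen-5(1H)-one | O=C1C[C@]2(O[Si](C)(C)C)[C@@H](C(C)C)CC[C@]2(C)CC=C1C | intermediate (key-step product)
21 | (3R,3aS,8aR)-3a-hydroxy-6,8a-dimethyl-3-(propan-2-yl)-2,3,3a,4,8,8a-hexahydroazulen-5(1H)-one | O=C1C[C@]2(O)[C@@H](C(C)C)CC[C@]2(C)CC=C1C | intermediate
22 | (3R,3aS,5R,8aR)-6,8a-dimethyl-3-(propan-2-yl)-1,2,3,3a,4,5,8,8a-octahydroazulene-3a,5-diol | O[C@@H]1C[C@]2(O)[C@@H](C(C)C)CC[C@]2(C)CC=C1C | intermediate
23 | 3,4-dimethoxybenzoyl chloride | COc1ccc(C(=O)Cl)cc1OC | starting material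
24 | (3R,3aS,5R,8aR)-3a-hydroxy-6,8a-dimethyl-3-(propan-2-yl)-1,2,3,3a,4,5,8,8a-octahydroazulen-5-yl 3,4-dimethoxybenzoate | COc1ccc(C(=O)O[C@@H]2C[C@]3(O)[C@@H](C(C)C)CC[C@]3(C)CC=C2C)cc1OC | target

Total step count: 15. Longest linear sequence: 15 steps (1 to 24).

Steps most likely to fail

Step 12. Hydrogen transfer from the silane to the C8 radical may outrun the 7-endo closure, or closure may drift to the 6-exo sense. The fallback closes ring B by ring-closing metathesis at C9=C10 and needs no radical cyclisation. It sets out from 14: nickel-catalysed reductive cross-electrophile coupling with vinyl bromide (NiI2, 4,4′-di-tert-butyl-2,2′-bipyridine, Zn, dimethylacetamide, rt) should replace iodine by a vinyl group and give the C7-allyl Weinreb amide F1. Isopropenylmagnesium bromide 15 should then convert it into the dienone F2. Second-generation Grubbs catalyst, RuCl2(H2IMes)(PCy3)(=CHPh), in toluene at 80 °C should join the allyl and isopropenyl termini with loss of ethene, and the route is rejoined at 20.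

Step 6. Non-directed hydrogenation from the methyl face may compete with hydroxyl delivery, the catalyst may deactivate on the slow tetrasubstituted enone, and the new α-centre may epimerise after reduction. The fallback gives up kinetic control: hydrogenation of 8 over Pd on carbon in ethyl acetate should give 9 together with the C5 epimer F3. Because C5 is α to the ketone, F3 is separated by chromatography, re-equilibrated with DBU in toluene and recycled, and the route is rejoined at 9.

Step 8. The amide enolate may act as a base and enolise the hindered ketone (with loss of C4 integrity), or the congested aldolate may revert on warming. The fallback sets out from 11 and uses an irreversible, weakly basic carbon nucleophile. Allylmagnesium bromide (THF, −78 °C) should add through a cyclic transition state from the same face to give the homoallylic alcohol F4, and TMSOTf with 2,6-lutidine should give the silyl ether F5. OsO4 (cat.) with NaIO4 and 2,6-lutidine in dioxane–water should cleave the alkene to the aldehyde F6. Addition of 15 should give the allylic alcohol F7, and Dess–Martin periodinane should oxidise it to 16, where the route is rejoined.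

Further compounds
F1 | step 12 | 2-[(1S,2R,5R)-2-methyl-2-(prop-2-en-1-yl)-5-(propan-2-yl)-1-[(trimethylsilyl)oxy]cyclopentyl]-N-methoxy-N-methylacetamide | CON(C)C(=O)C[C@]1(O[Si](C)(C)C)[C@@H](C(C)C)CC[C@]1(C)CC=C
F2 | step 12 | 1-[(1S,2R,5R)-2-methyl-2-(prop-2-en-1-yl)-5-(propan-2-yl)-1-[(trimethylsilyl)oxy]cyclopentyl]-3-methylbut-3-en-2-one | C=C(C)C(=O)C[C@]1(O[Si](C)(C)C)[C@@H](C(C)C)CC[C@]1(C)CC=C
F3 | step 6 | (2R,5S)-2-(hydroxymethyl)-2-methyl-5-(propan-2-yl)cyclopentan-1-one | O=C1[C@H](C(C)C)CC[C@]1(C)CO
F4 | step 8 | (1S,2S,5R)-2-(iodomethyl)-2-methyl-1-(prop-2-en-1-yl)-5-(propan-2-yl)cyclopentan-1-ol | C=CC[C@]1(O)[C@@H](C(C)C)CC[C@]1(C)CI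
F5 | step 8 | {[(1S,2S,5R)-2-(iodomethyl)-2-methyl-1-(prop-2-en-1-yl)-5-(propan-2-yl)cyclopentyl]oxy}trimethylsilane | C=CC[C@]1(O[Si](C)(C)C)[C@@H](C(C)C)CC[C@]1(C)CI
F6 | step 8 | 2-[(1S,2S,5R)-2-(iodomethyl)-2-methyl-5-(propan-2-yl)-1-[(trimethylsilyl)oxy]cyclopentyl]acetaldehyde | O=CC[C@]1(O[Si](C)(C)C)[C@@H](C(C)C)CC[C@]1(C)CI
F7 | step 8 | 1-[(1S,2S,5R)-2-(iodomethyl)-2-methyl-5-(propan-2-yl)-1-[(trimethylsilyl)oxy]cyclopentyl]-3-methylbut-3-en-2-ol (carbinol epimers) | C=C(C)C(O)C[C@]1(O[Si](C)(C)C)[C@@H](C(C)C)CC[C@]1(C)CI
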